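**Retrosynthetic overview**

1. Last bond: the methylene bridge. The target splits into an 8-hexanoyl-5,7-dihydroxy-2,2-dimethylchromene, an (R)-configured dearomatised acetyl-geranyl-methyl-phloroglucinol and formaldehyde (Knoevenagel/Michael union).
2. Key bond: the pyran O1–C2 bond of the chromene, a C–O bond closed by oxa-6π electrocyclisation of an ortho-quinone methide made from hexanoylphloroglucinol and prenal. This is the only ring built in the synthesis, and it leaves one aryl C–H for the bridge.
3. Quaternary stereocentre of ring B: enantioselective dearomative C-geranylation of 3-methylphloroacetophenone with geranyl acetate (new palladium/Trost-ligand step).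
4. Both acylphloroglucinols come from Friedel–Crafts acylation of phloroglucinol and 2-methylphloroglucinol.
5. Ring order: ring A is bought as the arene, then the pyran ring is fused on by C–O closure; ring B is bought as an arene and dearomatised (no ring formed); the two halves are joined last.

Assumption: the (R) label is the CIP descriptor of the enol tautomer drawn in the target SMILES, and the Trost-ligand antipode that gives this sense is fixed by experiment.

**Route**

Step 1
Reactants: 1 phloroglucinol (benzene-1,3,5-triol); 2 hexanoyl chloride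
Product: 3 1-(2,4,6-trihydroxyphenyl)hexan-1-one
Conditions: AlCl3 (3.5 equiv), PhNO2, 0 → 65 °C, 3 h; ice/1 M HCl
Reagents that add atoms: none
Why: Friedel–Crafts acylation of the threefold-activated, symmetrical arene gives a single C-acyl product because all ring carbons are equivalent and the aluminium-chelated aryl ketone is deactivated toward a second acylation.

Step 2
Reactants: 3 1-(2,4,6-trihydroxyphenyl)hexan-1-one; 4 3-methylbut-2-enal (prenal)
Product: 6 1-(5,7-dihydroxy-2,2-dimethyl-2H-chromen-8-yl)hexan-1-one, via ortho-quinone methide 5 (not isolated)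
Conditions: 4 (1.05 equiv), ethylenediammonium diacetate (EDDA, 20 mol%), toluene, 110 °C, Dean–Stark, 6 h
Reagents that add atoms: none
Why: Formal [3+3] chromene annulation (domino Knoevenagel condensation/oxa-6π electrocyclisation): the iminium of 4 is attacked by a free ring carbon of 3, loss of the amine gives quinone methide 5, and its ring carbonyl oxygen beside the hexanoyl-bearing carbon closes onto the dimethylvinyl terminus, forming the O1–C2 bond and restoring the aromatic ring; closure through the para oxygen (6-hexanoyl isomer) and double annulation are the side paths, removed by chromatography.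

Step 3
Reactants: 7 2-methylbenzene-1,3,5-triol (2-methylphloroglucinol); 8 acetyl chloride
Product: 9 1-(2,4,6-trihydroxy-3-methylphenyl)ethan-1-one
Conditions: 8 (1.05 equiv), AlCl3 (3 equiv), PhNO2, 0 → 60 °C; ice/1 M HCl
Reagents that add atoms: none
Why: Friedel–Crafts acylation; the two unsubstituted ring carbons of 7 are equivalent by symmetry, so only one mono-acetyl product can form, and the ketone deactivates the ring against diacylation.

Step 4
Reactants: 9 1-(2,4,6-trihydroxy-3-methylphenyl)ethan-1-one; 10 geranyl acetate [(2E)-3,7-dimethylocta-2,6-dien-1-yl acetate]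
Product: 11 (4R)-2-acetyl-4-[(2E)-3,7-dimethylocta-2,6-dien-1-yl]-3,5-dihydroxy-4-methylcyclohexa-2,5-dien-1-one
Conditions: Pd2(dba)3·CHCl3 (2.5 mol%), trans-N,N'-bis[2-(diphenylphosphino)benzoyl]cyclohexane-1,2-diamine (DACH-phenyl Trost ligand, 7.5 mol%; the antipode that gives the (4R) product), Et3N (1.2 equiv), 9 (1.5 equiv), degassed THF, 0 °C → rt; product extracted into aq. NaHCO3 and re-acidified
Reagents that add atoms: none
Why: Proposed new method: zerovalent palladium ionises geranyl acetate to the syn π-geranyl complex held in the chiral pocket of the diamide-bisphosphine ligand; the triethylammonium phenoxide of 9 (pKa about 8, a soft vinylogous β-diketone enolate) attacks the unhindered CH2 terminus from outside the metal, so the (E)-geranyl unit is delivered intact, any O-geranyl or O-linalyl ether formed first re-ionises (acidic phenoxide leaving group) and drains to carbon, and attack through the methyl-bearing, most electron-rich ring carbon C3 gives a strongly enolised β-triketone that cannot rearomatise; the ligand amide N–H hydrogen-bonds to the acetyl-chelated phenoxide and exposes one enantiotopic face of C3, which sets the (R) quaternary centre; closest known chemistry is the Trost asymmetric allylic alkylation that forms quaternary centres on prochiral cyclic enolates and the palladium-catalysed asymmetric allylic dearomatisation of naphthols, neither shown for acylphloroglucinols or geranyl electrophiles.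

Step 5
Reactants: 6 1-(5,7-dihydroxy-2,2-dimethyl-2H-chromen-8-yl)hexan-1-one; 11 (4R)-2-acetyl-4-[(2E)-3,7-dimethylocta-2,6-dien-1-yl]-3,5-dihydroxy-4-methylcyclohexa-2,5-dien-1-one; 12 formaldehyde (37% aqueous)
Product: 14 (4R)-2-acetyl-4-[(2E)-3,7-dimethylocta-2,6-dien-1-yl]-6-[(8-hexanoyl-5,7-dihydroxy-2,2-dimethyl-2H-chromen-6-yl)methyl]-3,5-dihydroxy-4-methylcyclohexa-2,5-dien-1-one (CNP0319887.1), via methylidene triketone 13 (not isolated)
Conditions: 6 (1.5 equiv), 12 (1.1 equiv), KOH (4 equiv, 1% in H2O/MeOH 1:1), 0 °C → rt, 30 min; 1 M HCl to pH 3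
Reagents that add atoms: none
Why: Classical formaldehyde bridging of an acylfilicinic-type acid with an acylphloroglucinol (Knoevenagel condensation then Michael addition): the most acidic C–H of 11 condenses with 12 to give enone 13, which is captured by the phenoxide of 6 at C6, its only free aromatic carbon, while the quaternary stereocentre, having no α-hydrogen, is untouched.

**Compound list**

1 | phloroglucinol (benzene-1,3,5-triol) | Oc1cc(O)cc(O)c1 | starting material
2 | hexanoyl chloride | CCCCCC(Cl)=O | starting material
3 | 1-(2,4,6-trihydroxyphenyl)hexan-1-one | CCCCCC(=O)c1c(O)cc(O)cc1O | intermediate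
4 | 3-methylbut-2-enal (prenal) | CC(C)=CC=O | starting material
5 | 2-hexanoyl-3,5-dihydroxy-6-(3-methylbut-2-en-1-ylidene)cyclohexa-2,4-dien-1-one (ortho-quinone methide, alkenyl group cis to the C1 carbonyl) | CCCCCC(=O)C1=C(O)C=C(O)/C(=C/C=C(C)C)C1=O | intermediate (not isolated)
6 | 1-(5,7-dihydroxy-2,2-dimethyl-2H-chromen-8-yl)hexan-1-one | CCCCCC(=O)c1c(O)cc(O)c2c1OC(C)(C)C=C2 | intermediate
7 | 2-methylbenzene-1,3,5-triol (2-methylphloroglucinol) | Cc1c(O)cc(O)cc1O | starting material
8 | acetyl chloride | CC(Cl)=O | starting material
9 | 1-(2,4,6-trihydroxy-3-methylphenyl)ethan-1-one | CC(=O)c1c(O)cc(O)c(C)c1O | intermediate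
10 | geranyl acetate, (2E)-3,7-dimethylocta-2,6-dien-1-yl acetate | CC(=O)OC/C=C(\C)CCC=C(C)C | starting material
11 | (4R)-2-acetyl-4-[(2E)-3,7-dimethylocta-2,6-dien-1-yl]-3,5-dihydroxy-4-methylcyclohexa-2,5-dien-1-one | CC(=O)C1=C(O)[C@](C)(C/C=C(\C)CCC=C(C)C)C(O)=CC1=O | intermediate
12 | formaldehyde | C=O | starting material
13 | (6S)-4-acetyl-6-[(2E)-3,7-dimethylocta-2,6-dien-1-yl]-5-hydroxy-6-methyl-2-methylidenecyclohex-4-ene-1,3-dione (same spatial arrangement as in 11; the descriptor changes only through the CIP priorities) | C=C1C(=O)[C@@](C)(C/C=C(\C)CCC=C(C)C)C(O)=C(C(C)=O)C1=O | intermediate (not isolated)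
14 | (4R)-2-acetyl-4-[(2E)-3,7-dimethylocta-2,6-dien-1-yl]-6-[(8-hexanoyl-5,7-dihydroxy-2,2-dimethyl-2H-chromen-6-yl)methyl]-3,5-dihydroxy-4-methylcyclohexa-2,5-dien-1-one (CNP0319887.1) | CCCCCC(=O)c1c(O)c(CC2=C(O)[C@@](C)(C/C=C(\C)CCC=C(C)C)C(O)=C(C(C)=O)C2=O)c(O)c2c1OC(C)(C)C=C2 | target

**Step count and risks**

Total steps: 5. Longest linear sequence: 3 steps (1 → 2 → 5, or 3 → 4 → 5).

Steps most likely to fail:

Step 4 (the proposed new step). The risks are competing attack through the unsubstituted ring carbon C5 (aromatic geranyl isomer), a second geranylation of the more acidic product, or an insufficient ee. Fallback with known chemistry: it sets out from 9. Alkylative dearomatisation with geranyl bromide and NaOMe in MeOH at 0 °C, the conditions by which acylfilicinic-type acids are made from acylphloroglucinols, gives racemic 2-acetyl-4-[(2E)-3,7-dimethylocta-2,6-dien-1-yl]-3,5-dihydroxy-4-methylcyclohexa-2,5-dien-1-one F1, isolated through its NaHCO3-soluble enol. The enantiomers are separated by preparative supercritical-fluid chromatography on an amylose tris(3,5-dimethylphenylcarbamate) phase (CO2/MeOH, 0.1% formic acid). The configuration is assigned by comparing the ECD of the derived dimer with the natural product. The (R)-enantiomer rejoins the route at 11.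

Step 2. The quinone methide can also close through the para oxygen (6-hexanoyl chromene), and a second prenal can add. Fallback: it sets out from 3. The non-chelated para hydroxyl is silylated selectively (chlorotriisopropylsilane, imidazole, DMF, 0 °C) to give 1-{2,6-dihydroxy-4-[tri(propan-2-yl)silyloxy]phenyl}hexan-1-one F2. The same prenal/EDDA annulation can then close only onto a chelated ortho oxygen, giving 1-{7-hydroxy-2,2-dimethyl-5-[tri(propan-2-yl)silyloxy]-2H-chromen-8-yl}hexan-1-one F3 as the sole regioisomer. Bu4NF/AcOH in THF at 0 °C removes the silyl group and the sequence rejoins the route at 6.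

Step 5. The one-pot bridging can give the two homodimers and base-induced scrambling of the bridge. Fallback: it sets out from 6. A Mannich reaction with dimethylmethyleneammonium iodide (MeCN, rt) gives 1-{6-[(dimethylamino)methyl]-5,7-dihydroxy-2,2-dimethyl-2H-chromen-8-yl}hexan-1-one F4. Heating F4 with 11 (1.0 equiv) in 1,4-dioxane at 90 °C expels dimethylamine, and the ortho-quinone methide of ring A so formed is trapped by the acidic ring carbon of 11. Only the hetero-dimer can form, and the sequence rejoins the route at 14.

Further compounds
F1 | step 4 | racemic 2-acetyl-4-[(2E)-3,7-dimethylocta-2,6-dien-1-yl]-3,5-dihydroxy-4-methylcyclohexa-2,5-dien-1-one | CC(=O)C1=C(O)C(C)(C/C=C(\C)CCC=C(C)C)C(O)=CC1=O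
F2 | step 2 | 1-{2,6-dihydroxy-4-[tri(propan-2-yl)silyloxy]phenyl}hexan-1-one | CCCCCC(=O)c1c(O)cc(O[Si](C(C)C)(C(C)C)C(C)C)cc1O
F3 | step 2 | 1-{7-hydroxy-2,2-dimethyl-5-[tri(propan-2-yl)silyloxy]-2H-chromen-8-yl}hexan-1-one | CCCCCC(=O)c1c(O)cc(O[Si](C(C)C)(C(C)C)C(C)C)c2c1OC(C)(C)C=C2
F4 | step 5 | 1-{6-[(dimethylamino)methyl]-5,7-dihydroxy-2,2-dimethyl-2H-chromen-8-yl}hexan-1-one | CCCCCC(=O)c1c(O)c(CN(C)C)c(O)c2c1OC(C)(C)C=C2
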